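**Plan**

- Retrosynthesis: the biaryl bond and the allyl–arene bond of the ether-bearing arene (ring A) are cut first (cross-couplings), then the aryl C–O bond to the tertiary carbinol C3 (aryl transfer from a diaryliodonium salt), then C3–CH3, C5–H and the side-chain C11–O bond, which leads back to a cyclopropane-fused enone.
- That enone is cut at C10–C1 and C4=C5 to carone and but-3-en-2-one; carone is cut at one cyclopropane bond back to (R)-carvone.
- Enabling feature: in the ether ring the O-bearing C3 lies 1,3 to the ring-fusion carbon C5 and 1,4 to the angular carbon C10, exactly where a Robinson annulation places its carbonyl. The second ring is a p-menthane unit (C10 methyl cis to the 2-hydroxypropan-2-yl group on C7) that maps onto carvone once the side chain is folded into a cyclopropane.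
- Forward order: cyclopropane closed on the carvone ring, ether ring closed by annulation, cyclopropane opened by water, trans ring fusion set, methyl added, O-arylation, allylation, biaryl coupling, desilylation.
- Stereochemistry: C7 comes from (R)-carvone; C10 from enolate alkylation anti to the gem-dimethylcyclopropane; C5 from Li/NH3 reduction; C3 from equatorial methyl delivery.

Key step: step 4

Remark: decalin locants C1–C11 follow eudesmane numbering and β is the face of the angular methyl group; the methyl-bearing α-carbon of 2, 3 and 4 is epimerisable and is planarised in step 4, so epimer mixtures at that carbon are carried on unseparated.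

**Route**

Step 1
Reactants: 1 (R)-(−)-carvone
Product: 2 (+)-dihydrocarvone, (2R,5R)-2-methyl-5-(prop-1-en-2-yl)cyclohexan-1-one
Conditions: Zn, KOH, EtOH/H2O, reflux
Reagents that add atoms: none
Why: Dissolving-metal conjugate reduction of the enone leaves the isolated isopropenyl alkene untouched; the new C2 centre is epimerisable and is erased later, and C5 is not involved.

Step 2
Reactants: 2 (+)-dihydrocarvone
Product: 3 (2R,5R)-5-(2-bromopropan-2-yl)-2-methylcyclohexan-1-one
Conditions: HBr (33% in AcOH), 0 °C
Reagents that add atoms: hydrogen bromide, SMILES Br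
Why: Markovnikov hydrobromination of the 1,1-disubstituted alkene gives the tertiary bromide through the tertiary cation, and no stereocentre is formed.

Step 3
Reactants: 3 bromo ketone
Product: 4 carone, (1S,3R,6R)-3,7,7-trimethylbicyclo[4.1.0]heptan-2-one
Conditions: KOH, MeOH, 0 °C to rt
Reagents that add atoms: none
Why: Intramolecular enolate alkylation (3-exo-tet, the classical carone synthesis): the enolate on the CH2 side displaces the tertiary bromide on the neighbouring ring carbon, the cis fusion is geometrically enforced and the carvone-derived centre is retained.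

Step 4
Reactants: 4 carone; 5 but-3-en-2-one
Product: 8 cyclopropane-fused tricyclic enone, via Michael diketone 6 (not isolated), via aldol ketol 7 (not isolated)
Conditions: KOH (cat.), EtOH/Et2O, −10 °C to rt, slow addition of 5; then KOH, EtOH, reflux
Reagents that add atoms: none
Why: Hydroxide generates the only possible enolate of 4, toward the methyl-bearing carbon, because the other α-carbon is a cyclopropane CH whose enolisation would put a double bond on the three-membered ring; this enolate adds to 5 in a Michael reaction and forms the C10–C1 bond of 6. The methyl ketone enolate of 6 then attacks the ring carbonyl in an aldol addition (6-enolendo-exo-trig closure of the ether ring) to give 7, and E1cB dehydration installs the C4=C5 enone of 8. The closest known reaction is the Robinson annulation of carone itself with alkyl vinyl ketones on the way to eudesmane enones. The single new stereocentre, quaternary C10, is controlled by the cis-fused gem-dimethylcyclopropane, whose inward methyl group shields its own face of the enolate, so the acceptor enters anti and the angular methyl ends cis to the CMe2 bridge, that is, cis to the future C7 side chain. The step needs alkylation at the substituted α-carbon and survival of the cyclopropane; the first is secured by the non-enolisable cyclopropyl position and the second by the purely basic medium.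

Step 5
Reactants: 8 tricyclic enone
Product: 9 (4aS,7R)-7-(2-hydroxypropan-2-yl)-4a-methyl-4,4a,5,6,7,8-hexahydronaphthalen-2(3H)-one
Conditions: aq. HClO4, dioxane, rt
Reagents that add atoms: water, SMILES O
Why: Acid-mediated homoconjugate opening of a vinylogous cyclopropyl ketone: O-protonation makes C5 a cyclopropylcarbinyl cation, the C6–C11 bond breaks toward the tertiary cation, water traps it and the dienol returns to the conjugated enone, so the C7–C11 bond and the centres C7 and C10 are untouched.

Step 6
Reactants: 9 hydroxy enone
Product: 10 trans-fused hydroxy decalone (3-oxo, 5α-H, 10β-CH3, 7β-C(CH3)2OH)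
Conditions: Li, NH3(l)/THF, −78 °C; then NH4Cl
Reagents that add atoms: none
Why: Dissolving-metal (Birch-type) enone reduction in which C5 is protonated axially, anti to the angular methyl group, setting the trans ring fusion (5α-H); the carbonyl is regenerated only on quenching, which limits over-reduction.

Step 7
Reactants: 10 hydroxy decalone
Product: 11 triethylsilyl ether of 10 (11-OSiEt3)
Conditions: Et3SiOTf, 2,6-lutidine, CH2Cl2, −78 to 0 °C
Reagents that add atoms: triethylsilyl trifluoromethanesulfonate, SMILES CC[Si](CC)(CC)OS(=O)(=O)C(F)(F)F
Why: Silylation of the hindered tertiary alcohol with a silyl triflate and a hindered pyridine base; any silyl enol ether formed at the ketone reverts to the same ketone on aqueous work-up, and no stereocentre changes.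

Step 8
Reactants: 11 silyloxy decalone
Product: 12 tertiary alcohol (3α-OH axial, 3β-CH3 equatorial, 5α-H, 10β-CH3, 11-OSiEt3)
Conditions: MeTi(OiPr)3, hexane/Et2O, 0 °C to rt
Reagents that add atoms: methyltitanium triisopropoxide, SMILES C[Ti](OC(C)C)(OC(C)C)OC(C)C
Why: Organotitanium carbonyl methylation: the bulky, weakly basic reagent should approach the unhindered C3 ketone along the equatorial β trajectory, away from the axial hydrogens on C1 and C5, setting C3 with equatorial CH3 and axial OH without enolisation.

Step 9
Reactants: 13 4-bromo-2-chloro-1-iodobenzene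
Product: 15 (4-bromo-2-chlorophenyl)(2,4,6-trimethoxyphenyl)iodonium tosylate, via hydroxy(tosyloxy)iodoarene 14 (not isolated)
Conditions: mCPBA, TsOH·H2O, MeCN, 77 °C; then 1,3,5-trimethoxybenzene
Reagents that add atoms: 1,3,5-trimethoxybenzene, SMILES COc1cc(OC)cc(OC)c1; p-toluenesulfonic acid monohydrate, SMILES Cc1ccc(cc1)S(=O)(=O)O.O
Why: One-pot peracid oxidation of the aryl iodide to the trivalent-iodine tosylate 14, followed by electrophilic aromatic substitution of the electron-rich arene at iodine, a standard synthesis of aryl(trimethoxyphenyl)iodonium salts that tolerates aryl halides.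

Step 10
Reactants: 12 tertiary alcohol; 15 iodonium tosylate
Product: 16 4-bromo-2-chlorophenyl ether of 12 (3α-OAr)
Conditions: NaH, toluene/THF, rt; then 15, rt
Reagents that add atoms: none
Why: Metal-free O-arylation of a tertiary alkoxide with a diaryliodonium salt (ligand exchange at iodine, then ligand coupling): the electron-poor, ortho-substituted 4-bromo-2-chlorophenyl group should transfer in preference to the electron-rich trimethoxyphenyl group, and the C3–O bond is never broken, so C3 keeps its configuration.

Step 11
Reactants: 16 bromo chloro aryl ether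
Product: 17 4-allyl-2-chlorophenyl ether
Conditions: allylboronic acid pinacol ester, Pd(PPh3)4, CsF, THF, 65 °C
Reagents that add atoms: allylboronic acid pinacol ester, SMILES C=CCB1OC(C)(C)C(C)(C)O1
Why: Suzuki–Miyaura allylation with zerovalent palladium: Pd(PPh3)4 inserts into the C–Br bond but not into the ortho C–Cl bond, and fluoride activates the allylboronate for transmetalation.

Step 12
Reactants: 18 4-bromophenol
Product: 19 allyl 4-bromophenyl ether
Conditions: allyl bromide, K2CO3, acetone, reflux
Reagents that add atoms: allyl bromide, SMILES C=CCBr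
Why: Williamson ether synthesis of the phenoxide with an allylic bromide.

Step 13
Reactants: 19 allyl 4-bromophenyl ether
Product: 20 2-allyl-4-bromophenol
Conditions: neat, 200 °C
Reagents that add atoms: none
Why: Aromatic Claisen rearrangement ([3,3]-sigmatropic shift, then tautomerisation) delivers the allyl group to the free ortho position, the para position being blocked by bromine.

Step 14
Reactants: 20 2-allyl-4-bromophenol
Product: 21 2-allyl-4-(4,4,5,5-tetramethyl-1,3,2-dioxaborolan-2-yl)phenol
Conditions: B2pin2, Pd(dppf)Cl2, KOAc, dioxane, 90 °C
Reagents that add atoms: bis(pinacolato)diboron, SMILES CC1(C)OB(OC1(C)C)B1OC(C)(C)C(C)(C)O1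
Why: Miyaura borylation of the aryl bromide, in which the weak base KOAc suppresses coupling of the product boronate; free phenols and allyl groups are tolerated.

Step 15
Reactants: 17 aryl chloride; 21 arylboronate
Product: 22 triethylsilyl ether of the target
Conditions: Pd(OAc)2, SPhos, K3PO4, toluene/H2O, 90 °C
Reagents that add atoms: none
Why: Suzuki–Miyaura biaryl coupling of an electron-rich ortho-alkoxy aryl chloride, for which the Pd(OAc)2/SPhos system is suited; the free phenol of 21 is tolerated as its phenoxide and no stereocentre is touched.

Step 16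
Reactants: 22 silyl ether
Product: 23 target, 2-[(2R,4aS,7R,8aS)-7-{[4′-hydroxy-3′,5-di(prop-2-en-1-yl)biphenyl-2-yl]oxy}-4a,7-dimethyldecahydronaphthalen-2-yl]propan-2-ol
Conditions: Bu4NF, THF, 50 °C
Reagents that add atoms: none
Why: Fluoride-mediated cleavage of the tertiary triethylsilyl ether under non-acidic conditions, which spares the acid-labile tertiary alkyl aryl ether and the allyl groups.

**Compound list**

1 | (R)-(−)-carvone | CC1=CC[C@@H](C(C)=C)CC1=O | starting material
2 | (+)-dihydrocarvone, (2R,5R), trans major | C[C@@H]1CC[C@@H](C(C)=C)CC1=O | intermediate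
3 | (2R,5R)-5-(2-bromopropan-2-yl)-2-methylcyclohexan-1-one | C[C@@H]1CC[C@@H](C(C)(C)Br)CC1=O | intermediate
4 | carone, (1S,3R,6R)-3,7,7-trimethylbicyclo[4.1.0]heptan-2-one (methyl trans to the CMe2 bridge drawn) | C[C@@H]1CC[C@@H]2[C@H](C1=O)C2(C)C | intermediate
5 | but-3-en-2-one | C=CC(C)=O | starting material
6 | Michael diketone, 3-methyl-3-(3-oxobutyl)carone with the oxobutyl chain anti to the CMe2 bridge (not isolated) | CC(=O)CC[C@]1(C)CC[C@@H]2[C@H](C1=O)C2(C)C | intermediate
7 | aldol ketol, 5-hydroxy-3-ketone, carbinol configuration undefined (not isolated) | O=C1CC[C@]2(C)CC[C@@H]3[C@H](C2(O)C1)C3(C)C | intermediate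
8 | tricyclic enone: 4-en-3-one, 10β-CH3, gem-dimethylcyclopropane cis-fused across C6–C7 on the β face | O=C1CC[C@]2(C)CC[C@@H]3[C@H](C2=C1)C3(C)C | intermediate
9 | (4aS,7R)-7-(2-hydroxypropan-2-yl)-4a-methyl-4,4a,5,6,7,8-hexahydronaphthalen-2(3H)-one | O=C1CC[C@]2(C)CC[C@@H](C(C)(C)O)CC2=C1 | intermediate
10 | trans-decalone: 3-oxo, 5α-H, 10β-CH3, 7β-(2-hydroxypropan-2-yl) | O=C1CC[C@]2(C)CC[C@@H](C(C)(C)O)C[C@H]2C1 | intermediate
11 | triethylsilyl ether of 10 | O=C1CC[C@]2(C)CC[C@@H](C(C)(C)O[Si](CC)(CC)CC)C[C@H]2C1 | intermediate
12 | tertiary alcohol: 3α-OH, 3β-CH3, 5α-H, 10β-CH3, 7β-C(CH3)2OSiEt3 | O[C@]1(C)CC[C@]2(C)CC[C@@H](C(C)(C)O[Si](CC)(CC)CC)C[C@H]2C1 | intermediate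
13 | 4-bromo-2-chloro-1-iodobenzene | Clc1cc(Br)ccc1I | starting material
14 | (4-bromo-2-chlorophenyl)(hydroxy)(tosyloxy)-λ3-iodane (not isolated) | Cc1ccc(cc1)S(=O)(=O)OI(O)c1ccc(Br)cc1Cl | intermediate
15 | (4-bromo-2-chlorophenyl)(2,4,6-trimethoxyphenyl)iodonium tosylate | COc1cc(OC)c([I+]c2ccc(Br)cc2Cl)c(OC)c1.Cc1ccc(cc1)S(=O)(=O)[O-] | intermediate
16 | 3α-(4-bromo-2-chlorophenoxy) ether of 12 | Clc1cc(Br)ccc1O[C@]1(C)CC[C@]2(C)CC[C@@H](C(C)(C)O[Si](CC)(CC)CC)C[C@H]2C1 | intermediate
17 | 3α-(4-allyl-2-chlorophenoxy) ether | C=CCc1ccc(O[C@]2(C)CC[C@]3(C)CC[C@@H](C(C)(C)O[Si](CC)(CC)CC)C[C@H]3C2)c(Cl)c1 | intermediate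
18 | 4-bromophenol | Oc1ccc(Br)cc1 | starting material
19 | allyl 4-bromophenyl ether | C=CCOc1ccc(Br)cc1 | intermediate
20 | 2-allyl-4-bromophenol | C=CCc1cc(Br)ccc1O | intermediate
21 | 2-allyl-4-(4,4,5,5-tetramethyl-1,3,2-dioxaborolan-2-yl)phenol | C=CCc1cc(B2OC(C)(C)C(C)(C)O2)ccc1O | intermediate
22 | triethylsilyl ether of the target | C=CCc1ccc(O[C@]2(C)CC[C@]3(C)CC[C@@H](C(C)(C)O[Si](CC)(CC)CC)C[C@H]3C2)c(-c2ccc(O)c(CC=C)c2)c1 | intermediate
23 | target (3R,5S,7R,10S in eudesmane numbering) | C=CCc1ccc(O[C@]2(C)CC[C@]3(C)CC[C@@H](C(C)(C)O)C[C@H]3C2)c(-c2ccc(O)c(CC=C)c2)c1 | target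

**Count and risks**

Total: 16 steps. Longest linear sequence: 12 steps from 1 (steps 1–8, 10, 11, 15, 16). Step 9 and steps 12–14 are side branches.

Steps most likely to fail:

1. Step 10. Ligand coupling at the congested axial tertiary alkoxide may be slow, so that base-induced aryne formation from the salt, its decomposition, or transfer of the wrong aryl group competes. The fallback replaces aryl transfer by nucleophilic aromatic substitution and sets out from 12. Deprotonation with KN(SiMe3)2 in THF and addition of 2-chloro-1-fluoro-4-nitrobenzene should displace the fluoride para to the nitro group and give the 2-chloro-4-nitrophenyl ether F1. Reduction with Fe and NH4Cl in EtOH/H2O gives the aniline F2. Sandmeyer bromination with t-BuONO and CuBr2 in MeCN gives the aryl bromide and returns to the route at 16.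

2. Step 4. Base-induced polymerisation of the vinyl ketone may outrun conjugate addition of the hindered, fully substituted enolate, and retro-Michael cleavage or incomplete dehydration may lower the throughput. The fallback keeps the same bond formations but runs the conjugate addition aprotically with a silyl-stabilised acceptor, setting out from 4. Deprotonation with LiN(iPr)2 in THF at −78 °C and addition of 3-(trimethylsilyl)but-3-en-2-one should give the α-silyl diketone F3, with the same facial control by the cyclopropane. KOH in MeOH at reflux then removes the silyl group and effects the aldol condensation, passing through 6 and 7 and returning at 8.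

3. Step 8. Facial selectivity of the methyl addition may be insufficient, or addition of the weakly reactive titanium reagent may be sluggish. The fallback builds the carbinol in two steps from 11. Corey–Chaykovsky epoxidation with dimethylsulfoxonium methylide (Me3S(O)I, NaH, DMSO, rt) forms the C–C bond reversibly and therefore equatorially, giving the spiro-epoxide F4 with axial α-oxygen. LiAlH4 in THF opens F4 at the CH2 terminus and returns at 12, the silyl ether being stable to both reagents.

**Further compounds**

F1 | step 10 | 3α-(2-chloro-4-nitrophenoxy) ether of 12 | [O-][N+](=O)c1ccc(O[C@]2(C)CC[C@]3(C)CC[C@@H](C(C)(C)O[Si](CC)(CC)CC)C[C@H]3C2)c(Cl)c1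
F2 | step 10 | 3α-(4-amino-2-chlorophenoxy) ether of 12 | Nc1ccc(O[C@]2(C)CC[C@]3(C)CC[C@@H](C(C)(C)O[Si](CC)(CC)CC)C[C@H]3C2)c(Cl)c1
F3 | step 4 | α-silyl diketone, 3-methyl-3-[3-oxo-2-(trimethylsilyl)butyl]carone, silyl-bearing carbon undefined | CC(=O)C([Si](C)(C)C)C[C@]1(C)CC[C@@H]2[C@H](C1=O)C2(C)C
F4 | step 8 | C3 spiro-epoxide of 11 with α-oxygen and β-CH2 | C1O[C@@]12CC[C@]3(C)CC[C@@H](C(C)(C)O[Si](CC)(CC)CC)C[C@H]3C2
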